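**Plan**

- Retrosynthetic cuts (acyl chain numbered C1′ = carbonyl to C18′; ring atoms by 1-benzoxepine locants): first C3′–C4′ of the octadecanoyl chain, giving acrylate 9 and the n-C15 Grignard reagent 11; then the acyl C–O bond, giving alcohol 7; then C4=C5 of the oxepine (intramolecular Wittig) and O1–C2 (Williamson), giving salicylaldehyde 1 and dichloride 2.
- Forward order: O1–C2 ether, phosphonium salt, Wittig closure of the seven-membered ring (the C3 methylidene arrives with 2), ester to CH2OH, acryloylation, and the C15 chain joined in the last step.
- Enabling feature: C3′ lies β to the ester carbonyl C1′, so C2′=C3′ of an acrylate is the only carbonyl-polarised alkene. The C3(=CH2)–C4=C5 diene of the dihydrooxepine ring, conjugated to the benzene ring, carries no acceptor group and should be inert to an organocopper nucleophile.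
- Stereochemistry: the target has no stereocentre; the C4=C5 alkene is cis by ring constraint in the Wittig closure.

Key step: step 7

**Route**

Step 1
Reactants: 1 methyl 3-formyl-4-hydroxybenzoate; 2 3-chloro-2-(chloromethyl)prop-1-ene (4 equiv)
Product: 3 methyl 4-{[2-(chloromethyl)prop-2-en-1-yl]oxy}-3-formylbenzoate
Conditions: K2CO3, DMF, 50 °C
Reagents that add atoms: none
Why: Williamson ether synthesis in which the acidified salicylaldehyde phenoxide displaces one allylic chloride (SN2), the excess of symmetrical dichloride 2 suppressing double substitution.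

Step 2
Reactants: 3 methyl 4-{[2-(chloromethyl)prop-2-en-1-yl]oxy}-3-formylbenzoate
Product: 4 (2-{[2-formyl-4-(methoxycarbonyl)phenoxy]methyl}prop-2-en-1-yl)triphenylphosphonium chloride
Conditions: PPh3 (1.1 equiv), MeCN, reflux
Reagents that add atoms: triphenylphosphine, c1ccc(cc1)P(c1ccccc1)c1ccccc1
Why: SN2 quaternisation of triphenylphosphine by the primary allylic chloride (phosphonium salt formation), which the aryl aldehyde and the ester tolerate.

Step 3
Reactants: 4 (2-{[2-formyl-4-(methoxycarbonyl)phenoxy]methyl}prop-2-en-1-yl)triphenylphosphonium chloride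
Product: 6 methyl 3-methylidene-2,3-dihydro-1-benzoxepine-7-carboxylate, via allylic phosphonium ylide 5 (not isolated)
Conditions: NaHMDS (1.05 equiv), THF (0.01 M), −78 °C to rt
Reagents that add atoms: none
Why: Intramolecular Wittig olefination in which the α-carbon of the semi-stabilised allylic ylide attacks the ortho aldehyde and oxaphosphetane collapse closes the seven-membered ring, with C4=C5 necessarily cis and the C3 methylidene already in place, high dilution disfavouring intermolecular olefination.

Step 4
Reactants: 6 methyl 3-methylidene-2,3-dihydro-1-benzoxepine-7-carboxylate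
Product: 7 (3-methylidene-2,3-dihydro-1-benzoxepin-7-yl)methanol
Conditions: DIBAL-H (2.3 equiv), CH2Cl2, −78 to 0 °C; aq. Rochelle salt
Reagents that add atoms: none
Why: DIBAL-H reduction of the aryl methyl ester to the benzylic alcohol, the unpolarised diene not being hydroaluminated at low temperature.

Step 5
Reactants: 7 (3-methylidene-2,3-dihydro-1-benzoxepin-7-yl)methanol; 8 acryloyl chloride (1.2 equiv)
Product: 9 (3-methylidene-2,3-dihydro-1-benzoxepin-7-yl)methyl prop-2-enoate
Conditions: Et3N (1.5 equiv), DMAP (cat.), BHT (trace), CH2Cl2, 0 °C
Reagents that add atoms: none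
Why: O-acylation of a primary benzylic alcohol by an acid chloride (nucleophilic acyl substitution), the amine base scavenging HCl so that the acid-sensitive p-alkoxybenzylic position is not ionised.

Step 6
Reactants: 10 1-bromopentadecane
Product: 11 pentadecylmagnesium bromide (titrated THF solution, used directly)
Conditions: Mg turnings (1.2 equiv), I2 (cat.), THF, 45 °C
Reagents that add atoms: magnesium, [Mg]
Why: Grignard reagent formation by insertion of magnesium into the primary C–Br bond.

Step 7
Reactants: 9 (3-methylidene-2,3-dihydro-1-benzoxepin-7-yl)methyl prop-2-enoate; 11 pentadecylmagnesium bromide (1.3 equiv)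
Product: 13 (3-methylidene-2,3-dihydro-1-benzoxepin-7-yl)methyl octadecanoate, via trimethylsilyl ketene acetal 12 (not isolated)
Conditions: CuBr·SMe2 (10 mol %), TMSCl (2 equiv), THF, −78 °C, slow addition of 11; then sat. aq. NH4Cl, rt
Reagents that add atoms: none
Why: Transmetalation of 11 to copper(I) gives a pentadecylcuprate that π-complexes the C2′=C3′ bond of the acrylate in 9 and adds oxidatively at C3′ to a Cu(III) β-cuprio enolate; TMSCl silylates the enolate oxygen and reductive elimination then forms the C3′–C4′ bond, releasing Cu(I) and silyl ketene acetal 12, which aqueous NH4Cl hydrolyses to ester 13. The closest known reaction type is the copper-catalysed, TMSCl-accelerated conjugate addition of Grignard reagents to α,β-unsaturated esters, used with acrylates as a three-carbon homologation to fatty esters. No ring is closed and no stereocentre is formed in this step. The selectivities needed are 1,4- over 1,2-addition to the ester and reaction at the acrylate in preference to the C3(=CH2)–C4=C5 diene and the allylic O1–C2 aryl ether of the oxepine ring. They are secured because the acrylate is the only alkene polarised by a carbonyl group, the soft cuprate prefers its β-carbon, and at −78 °C neither the acceptor-free diene nor the poor aryloxide leaving group should react. In situ O-silylation removes the enolate, so it cannot add to a second acrylate, and slow addition keeps the concentration of free Grignard reagent low.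

**Compound list**

1 | methyl 3-formyl-4-hydroxybenzoate | COC(=O)c1ccc(O)c(C=O)c1 | starting material
2 | 3-chloro-2-(chloromethyl)prop-1-ene | C=C(CCl)CCl | starting material
3 | methyl 4-{[2-(chloromethyl)prop-2-en-1-yl]oxy}-3-formylbenzoate | COC(=O)c1ccc(OCC(=C)CCl)c(C=O)c1 | intermediate
4 | (2-{[2-formyl-4-(methoxycarbonyl)phenoxy]methyl}prop-2-en-1-yl)triphenylphosphonium chloride | COC(=O)c1ccc(OCC(=C)C[P+](c2ccccc2)(c2ccccc2)c2ccccc2)c(C=O)c1.[Cl-] | intermediate
5 | allylic phosphonium ylide, methyl 3-formyl-4-({2-[(triphenylphosphoranylidene)methyl]prop-2-en-1-yl}oxy)benzoate | COC(=O)c1ccc(OCC(=C)C=P(c2ccccc2)(c2ccccc2)c2ccccc2)c(C=O)c1 | intermediate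
6 | methyl 3-methylidene-2,3-dihydro-1-benzoxepine-7-carboxylate (C4=C5 cis, in ring) | C=C1C=Cc2cc(C(=O)OC)ccc2OC1 | intermediate
7 | (3-methylidene-2,3-dihydro-1-benzoxepin-7-yl)methanol | C=C1C=Cc2cc(CO)ccc2OC1 | intermediate
8 | acryloyl chloride (prop-2-enoyl chloride) | C=CC(=O)Cl | starting material
9 | (3-methylidene-2,3-dihydro-1-benzoxepin-7-yl)methyl prop-2-enoate | C=C1C=Cc2cc(COC(=O)C=C)ccc2OC1 | intermediate
10 | 1-bromopentadecane | CCCCCCCCCCCCCCCBr | starting material
11 | pentadecylmagnesium bromide | CCCCCCCCCCCCCCC[Mg]Br | intermediate
12 | trimethylsilyl ketene acetal, [(1-{[(3-methylidene-2,3-dihydro-1-benzoxepin-7-yl)methyl]oxy}octadec-1-en-1-yl)oxy]trimethylsilane (E/Z mixture) | C=C1C=Cc2cc(COC(O[Si](C)(C)C)=CCCCCCCCCCCCCCCCC)ccc2OC1 | intermediate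
13 | (3-methylidene-2,3-dihydro-1-benzoxepin-7-yl)methyl octadecanoate | C=C1C=Cc2cc(COC(=O)CCCCCCCCCCCCCCCCC)ccc2OC1 | target

**Step count**

Total steps: 7. Longest linear sequence: 6 steps (steps 1–5 and 7); step 6 is a one-step side branch.

**Steps most likely to fail**

Step 3 (seven-membered ring Wittig closure). Intermolecular olefination to oligomers may outrun ring closure, and a prototropic shift of the allylic ylide to the conjugated vinylphosphonium salt may drain the reactive species. The fallback sets out from compound 1 and comes back at compound 6, closing the ring by metathesis instead of olefination. Aldehyde 1 would be methylenated with Ph3P=CH2 (2.2 equiv, THF) to methyl 4-hydroxy-3-vinylbenzoate F1. The phenoxide of F1 would open 2-vinyloxirane at its terminal carbon (K2CO3, DMF, 70 °C) to give racemic methyl 4-[(2-hydroxybut-3-en-1-yl)oxy]-3-vinylbenzoate F2. Ring-closing metathesis (Grubbs II, CH2Cl2, 40 °C) should give racemic methyl 3-hydroxy-2,3-dihydro-1-benzoxepine-7-carboxylate F3. Dess–Martin oxidation would give methyl 3-oxo-2,3-dihydro-1-benzoxepine-7-carboxylate F4, and Wittig methylenation of the ketone (Ph3P=CH2, THF, −78 to 0 °C) would install the C3 methylidene and deliver 6.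

Step 7 (conjugate addition). Failure modes are 1,2-addition of the Grignard reagent to the ester, anionic oligomerisation of the acrylate, and copper-mediated allylic substitution at the O1–C2 aryl ether of the ring. The fallback sets out from compounds 11 and 7 and comes back at compound 13, forming the same C3′–C4′ bond away from the sensitive diene. Grignard reagent 11 would open β-propiolactone (oxetan-2-one) at its β-carbon under CuCl catalysis (THF, 0 °C; HCl work-up) to give octadecanoic acid F5. Carbodiimide esterification of F5 with alcohol 7 (EDC·HCl, DMAP, CH2Cl2, rt) should then give 13.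

Step 5 (acryloylation). The HCl formed may ionise the electron-rich p-alkoxybenzylic position before the base intercepts it, and the acrylate may polymerise during acylation. The fallback sets out from compound 7 and comes back at compound 9 by activating the alcohol instead of the acid: Mitsunobu esterification of 7 with acrylic acid (PPh3, DIAD, THF, 0 °C) forms the O–CH2 bond under neutral, chloride-free conditions and makes no new compound on the way.

Further compounds
F1 | step 3 | methyl 4-hydroxy-3-vinylbenzoate | COC(=O)c1ccc(O)c(C=C)c1
F2 | step 3 | methyl 4-[(2-hydroxybut-3-en-1-yl)oxy]-3-vinylbenzoate (racemic) | COC(=O)c1ccc(OCC(O)C=C)c(C=C)c1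
F3 | step 3 | methyl 3-hydroxy-2,3-dihydro-1-benzoxepine-7-carboxylate (racemic) | COC(=O)c1ccc2OCC(O)C=Cc2c1
F4 | step 3 | methyl 3-oxo-2,3-dihydro-1-benzoxepine-7-carboxylate | COC(=O)c1ccc2OCC(=O)C=Cc2c1
F5 | step 7 | octadecanoic acid | CCCCCCCCCCCCCCCCCC(=O)O
F0 | step 5 | none | none
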